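## Analysis of the target

5'-Methoxyhydnocarpin is a flavonolignan: rings A and C form a 5,7-dihydroxychromen-4-one, C2 of ring C is bonded to C1' of ring B, and ring B is fused through the oxygens on C3' and C4' to a 2,3-dihydro-1,4-dioxine ring and carries a methoxy group on C5'. In the dioxane ring, Cα (bonded to the oxygen on C3') bears the 4-hydroxy-3-methoxyphenyl ring and Cβ (bonded to the oxygen on C4') bears the hydroxymethyl group. Cα and Cβ are the only stereocentres; they are vicinal, both R, and this places aryl and hydroxymethyl trans on the dioxane ring. The Cα–O bond is a benzylic aryl ether para to a phenolic oxygen, so acid or strong base can ionise it towards a quinone-methide-like species, with epimerisation or ring opening as the result. Three free phenols (O5 is hydrogen-bonded to the C4 carbonyl) stand beside two aryl methyl ethers, so no O-demethylation can be used at the end and every phenol protecting group must come off without touching a methoxy group. The difficulty is threefold: the regiochemistry of the dioxane (which ring-B oxygen carries which carbon), the trans (R,R) configuration, and the union of this fragile, enantiopure benzodioxane with a phloroglucinol-type chromone under conditions milder than the strong bases and oxidants of classical flavone syntheses. The strategy rests on ring C (O1, C2, C3, C4, C4a, C8a), the only link between ring A and the ring-B unit: C4 is a lone carbonyl carbon between C4a and C3, C2–C3 is a two-carbon unit on C1', and O1 is a phenol oxygen of ring A, so ring C can be assembled from an ortho-iodophenol, carbon monoxide and an arylalkyne.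

## Retrosynthetic reasoning

Target 23 is first traced back to the fully protected flavone 22. Only protecting-group bonds are cut: three methoxymethyl ethers (on O5, O7 and the guaiacyl oxygen) and the silyl ether on the primary oxygen. All four fall under one mild acid solvolysis that leaves the two methoxy groups alone. The forward step has to do this without ionising the Cα–O bond.

Protected flavone 22 is cut at C4a–C4, C4–C3 and O1–C2, which takes ring C apart completely. C4 becomes carbon monoxide 19. Ring A becomes iodophenol 5, with iodine on the future C4a, the free hydroxyl as the future O1 and the other two oxygens as acetals. C2–C3 with the whole ring B–dioxane unit becomes terminal alkyne 18. This cut is preferred to one in ring A or in the dioxane because it is the most convergent: both stereocentres arrive finished in 18, ring A is an aromatic building block with its oxygen pattern complete, and the union runs under weakly basic conditions. The forward reaction has to insert 19 before the alkyne is transferred and then close the six-membered ring rather than the five-membered one.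

Alkyne 18 is traced through silylalkyne 17 to aryl bromide 16 by cutting the C1'–C(sp) bond. A bromide is carried at C1' instead of a formyl group because an aldehyde on ring B would be a second acceptor in the aldol step that builds the side chain. A free alkyne would not pass the copper-mediated ring closure either. The bromide stays inert until the Sonogashira coupling calls on it.

Bromide 16 is opened at the aryl–oxygen bond between C3' and the oxygen on Cα, giving alcohol 15. The Cα–O bond is deliberately not the one cut: if it stays intact, the configuration of both carbons passes through the closure unchanged. The forward reaction, a copper-catalysed intramolecular etherification, must pick the bromide ortho to the ether oxygen and leave the para one; ring size ensures this.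

Alcohol 15 comes from diol 14 by silylation of the primary hydroxyl, and 14 from aldol adduct 13 by reductive removal of the auxiliary. These functional-group changes turn the acyl carbon into the hydroxymethyl carbon and remove the enolisable carbonyl before any strongly basic step.

Adduct 13 is cut at the Cα–Cβ bond into imide 10 and aldehyde 7. This single bond formation creates both stereocentres. A boron-mediated syn aldol gives the (2S,3R) adduct, in which the two oxygens lie on the same side of the zigzag chain carbonyl–Cβ–Cα–aryl. When the dioxane is later closed through these two oxygens without breaking either C–O bond, the chain ends (hydroxymethyl carbon and aryl) end up trans, and the descriptors become (R,R).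

Imide 10 is cut at the O–CH2 bond into phenol 8 and chloroacetyl imide 9, and aldehyde 7 comes from vanillin 6 by protection. The phenol oxygen of 8 sits between the methoxy-bearing carbon and a brominated carbon, so alkylating it fixes the regiochemistry of the dioxane from the start. This oxygen becomes the one on C4' bonded to Cβ, the ortho bromide marks C3' and the para bromide marks C1'.

Iodophenol 5 is cut at the C–I bond to phenol 4, and 4 at its C–OH bond to bis-ether 2 through boronate 3; 2 comes from resorcinol 1. Introducing the third oxygen at the only unhindered C–H of 2 avoids the statistical protection of a triol. The iodination of 4 then has to choose the position between the hydroxyl and one acetal over the position between the two acetals.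

## Alternatives that were turned down

Alternative 1: closure of the dioxane at Cα through a benzylic cation.
- Disconnection: the bond between Cα and the oxygen on C3' in benzodioxane aldehyde A1, leading back to open-chain aryl ether A2. In A2 only Cβ is configured, and the C3' phenol, the primary alcohol and the guaiacyl phenol are masked as acetals.
- Forward key step: aqueous CF3CO2H removes the acetals of A2 and ionises the benzylic carbinol to a cation stabilised by the para oxygen. The freed C3' phenol adds to Cα and the six-membered ring closes. Trans A1 is preferred because opening and closing are reversible and aryl and hydroxymethyl prefer to be diequatorial.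
- For it: only one stereocentre is made deliberately, either carbinol epimer of A2 converges, no metal is needed, and deprotection and closure are one operation.
- Against it: the trans configuration is held by an energy difference and not by a mechanism, so some cis isomer is to be expected as a diastereomeric impurity. The cation forms next to two electron-rich arenes and an aldehyde, which invites Friedel–Crafts-type side reactions. A1 leaves the step with phenol and primary alcohol free, so two protections precede any flavone-forming reaction. Ring C still has to be built afterwards.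
- Comparison: this alternative is stronger on stereochemical economy, since it controls one centre where the chosen route controls two. The chosen route offers instead a closed, auxiliary-controlled aldol transition state for both centres, a ring closure that breaks no bond to either, and a late, convergent construction of ring C.

Alternative 2: cis-glycidate opening followed by O-arylation.
- Disconnection: both the Cα–O bond and the C4'–O bond of the dioxane in diester A3, leading back to bromophenol A4 and cis-glycidate A5.
- Forward key step: the caesium phenoxide of A4 (Cs2CO3) opens A5 at benzylic Cα with inversion. The released Cβ alkoxide is then arylated at the C4'–Br carbon under CuI (monovalent copper), which closes the ring as trans A3.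
- For it: two C–O bonds and the ring form in one flask, the chirality can come from a catalytic asymmetric epoxidation instead of a stoichiometric auxiliary, and it is the shortest access to the benzodioxane.
- Against it: Cα of A5 is a para-alkoxybenzylic epoxide carbon, so its opening drifts towards an ionised pathway and the inversion can leak. In the alkoxide and in A3, Cβ–H is alpha to an ester and beta to an aryloxy group, so at coupling temperatures carbonate base threatens epimerisation and eliminative opening of the dioxane. The C4'–Br of A4 is flanked by two oxygen-bearing carbons and is hindered. A3 then carries two esters that must be told apart, and the ring-B ester needs several steps to become a flavone carbon.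
- Comparison: this alternative is stronger on step count and atom economy for the dioxane. The chosen route offers stereochemical security (no enolisable centre is present during the copper step) and a ring-B bromide that maps directly onto the alkyne needed for ring C.

Alternative 3: ring A by a polyketide-type Claisen cyclisation.
- Disconnection: the C4a–C5 bond of ring A in 5,7-dihydroxyflavone A6, leading back to pyranone keto ester A7, a 6-aryl-4-pyranone with a 3-oxobutanoate chain on the future C8a.
- Forward key step: Mg(OMe)2 forms the extended enolate of A7, C4a attacks the ester carbon C5, the six-membered ring closes and enolisation aromatises it to the 5,7-diol.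
- For it: no palladium and no carbon monoxide, no regiochemical question on an iodophenol, and the ring-A phenols appear unprotected, so fewer protecting groups are carried.
- Against it: A7 must be built by stepwise chain extension on the chiral benzodioxane, which makes the route linear on the most valuable material. A7 has several acidic sites and several electrophilic carbonyls, so other closures (aldol-type ring formation, O-acylation, methoxide attack on the pyranone) compete with the wanted Claisen mode. C4a of a 4-pyranone is only a weak vinylogous nucleophile.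
- Comparison: this alternative is stronger on protecting-group economy and on avoiding a toxic gas. The chosen route buys ring A as a finished arene and exposes the chiral fragment to only two steps after the union.

Key step: step 12

Assumption: 2,4-dibromo-6-methoxyphenol (8) and (S)-4-benzyl-3-(chloroacetyl)oxazolidin-2-one (9) are treated as purchasable building blocks.

## Route

Step 1
Reactants: 1 resorcinol
Product: 2 1,3-bis(methoxymethoxy)benzene
Conditions: MOMCl (2.5 equiv), i-Pr2NEt (3 equiv), CH2Cl2, 0 °C to rt
Reagents that add atoms: chloromethyl methyl ether, COCCl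
Why: Exhaustive O-alkylation of both phenols to the mixed acetals; both hydroxyls react, so there is no selectivity question.

Step 2
Reactants: 2 1,3-bis(methoxymethoxy)benzene
Product: 4 3,5-bis(methoxymethoxy)phenol, via arylboronate 3 (not isolated)
Conditions: [Ir(OMe)(cod)]2 (1.5 mol %), 4,4'-di-tert-butyl-2,2'-bipyridine (3 mol %), B2pin2 (0.55 equiv), THF, 70 °C; then NaOH (aq), 30% H2O2, 0 °C to rt
Reagents that add atoms: hydrogen peroxide, OO (the new phenol oxygen of 4); bis(pinacolato)diboron, CC1(C)OB(OC1(C)C)B1OC(C)(C)C(C)(C)O1 (boron of intermediate 3 only)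
Why: Iridium-catalysed aromatic C–H borylation is sterically controlled and C5 is the only ring position without an ortho substituent; oxidation of the boronate then gives the phenol at the same carbon (borylation–oxidation sequence) under basic conditions that leave the acetals alone.

Step 3
Reactants: 4 3,5-bis(methoxymethoxy)phenol
Product: 5 2-iodo-3,5-bis(methoxymethoxy)phenol
Conditions: NIS (1.0 equiv), CH2Cl2, −40 to 0 °C, dark
Reagents that add atoms: N-iodosuccinimide, O=C1CCC(=O)N1I
Why: Electrophilic aromatic iodination of a phloroglucinol-type ring under neutral conditions; the two positions between the hydroxyl and one acetal are less hindered than the position between the two acetals and count double, and one equivalent at low temperature limits di-iodination.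

Step 4
Reactants: 6 vanillin
Product: 7 3-methoxy-4-(methoxymethoxy)benzaldehyde
Conditions: MOMCl (1.3 equiv), i-Pr2NEt (1.6 equiv), CH2Cl2, 0 °C to rt
Reagents that add atoms: chloromethyl methyl ether, COCCl
Why: Phenol O-alkylation to the methoxymethyl ether, which survives the boron aldol, hydride, carbonate and palladium steps and falls in the final acid step.

Step 5
Reactants: 8 2,4-dibromo-6-methoxyphenol; 9 (S)-4-benzyl-3-(chloroacetyl)oxazolidin-2-one
Product: 10 (S)-4-benzyl-3-[(2,4-dibromo-6-methoxyphenoxy)acetyl]oxazolidin-2-one
Conditions: K2CO3 (1.5 equiv), NaI (10 mol %), DMF, rt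
Reagents that add atoms: none
Why: Williamson etherification of the acidic dibromophenol with an activated alpha-halo imide (iodide catalysis); it fixes which ring-B oxygen will carry Cβ.

Step 6
Reactants: 10 (S)-4-benzyl-3-[(2,4-dibromo-6-methoxyphenoxy)acetyl]oxazolidin-2-one; 7 3-methoxy-4-(methoxymethoxy)benzaldehyde
Product: 13 (S)-4-benzyl-3-[(2S,3R)-2-(2,4-dibromo-6-methoxyphenoxy)-3-hydroxy-3-[3-methoxy-4-(methoxymethoxy)phenyl]propanoyl]oxazolidin-2-one, via boron enolate 11 (not isolated), via boron aldolate 12 (not isolated)
Conditions: n-Bu2BOTf (1.2 equiv), i-Pr2NEt (1.4 equiv), CH2Cl2, −78 to 0 °C; then 7, −78 to 0 °C; then pH 7 buffer, MeOH, 30% H2O2, 0 °C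
Reagents that add atoms: dibutylboron trifluoromethanesulfonate, CCCCB(CCCC)OS(=O)(=O)C(F)(F)F (boron and butyl groups of intermediates 11 and 12 only)
Why: Evans syn aldol: soft enolisation gives the Z boron enolate 11, which adds to 7 through a chair Zimmerman–Traxler transition state with the aldehyde aryl group equatorial, on the enolate face away from the benzyl group of the dipole-opposed auxiliary; this sets Cβ as S and Cα as R in 13 (syn), the arrangement that becomes trans (R,R) in the dioxane. Aryloxyacetyl imides and electron-rich aromatic aldehydes are established partners, and the aryl bromides and the aryl acetal tolerate the conditions and the buffered peroxide work-up.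

Step 7
Reactants: 13 (S)-4-benzyl-3-[(2S,3R)-2-(2,4-dibromo-6-methoxyphenoxy)-3-hydroxy-3-[3-methoxy-4-(methoxymethoxy)phenyl]propanoyl]oxazolidin-2-one
Product: 14 (1R,2R)-2-(2,4-dibromo-6-methoxyphenoxy)-1-[3-methoxy-4-(methoxymethoxy)phenyl]propane-1,3-diol
Conditions: LiBH4 (2 equiv), MeOH (1 equiv), THF, 0 °C
Reagents that add atoms: none
Why: Reductive cleavage of the N-acyl oxazolidinone to the primary alcohol with release of the auxiliary; no bond to a stereocentre is touched, and the Cβ descriptor changes from S to R only because CH2OH ranks below Cα.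

Step 8
Reactants: 14 (1R,2R)-2-(2,4-dibromo-6-methoxyphenoxy)-1-[3-methoxy-4-(methoxymethoxy)phenyl]propane-1,3-diol
Product: 15 (1R,2R)-3-[tert-butyl(dimethyl)silyl]oxy-2-(2,4-dibromo-6-methoxyphenoxy)-1-[3-methoxy-4-(methoxymethoxy)phenyl]propan-1-ol
Conditions: TBSCl (1.05 equiv), imidazole (2 equiv), CH2Cl2, 0 °C
Reagents that add atoms: tert-butyldimethylsilyl chloride, CC(C)(C)[Si](C)(C)Cl
Why: Selective silylation of the primary hydroxyl over the hindered secondary benzylic one, so that only the Cα oxygen can take part in the ring closure.

Step 9
Reactants: 15 (1R,2R)-3-[tert-butyl(dimethyl)silyl]oxy-2-(2,4-dibromo-6-methoxyphenoxy)-1-[3-methoxy-4-(methoxymethoxy)phenyl]propan-1-ol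
Product: 16 tert-butyl{[(2R,3R)-6-bromo-8-methoxy-3-[3-methoxy-4-(methoxymethoxy)phenyl]-2,3-dihydro-1,4-benzodioxin-2-yl]methoxy}dimethylsilane
Conditions: CuI (10 mol %), 3,4,7,8-tetramethyl-1,10-phenanthroline (20 mol %), Cs2CO3 (2 equiv), toluene, 100 °C
Reagents that add atoms: none
Why: Ullmann-type copper-catalysed intramolecular O-arylation: the alkoxide bound to monovalent copper can reach only the C–Br bond ortho to the ether oxygen (six-membered ring), so the para bromide is kept. The Cα–O and Cβ–O bonds are not broken, so both stereocentres are retained and the syn adduct gives the trans (2R,3R) dioxane.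

Step 10
Reactants: 16 tert-butyl{[(2R,3R)-6-bromo-8-methoxy-3-[3-methoxy-4-(methoxymethoxy)phenyl]-2,3-dihydro-1,4-benzodioxin-2-yl]methoxy}dimethylsilane
Product: 17 tert-butyl{[(2R,3R)-8-methoxy-3-[3-methoxy-4-(methoxymethoxy)phenyl]-6-[(trimethylsilyl)ethynyl]-2,3-dihydro-1,4-benzodioxin-2-yl]methoxy}dimethylsilane
Conditions: ethynyltrimethylsilane (1.5 equiv), PdCl2(PhCN)2 (3 mol %), t-Bu3P·HBF4 (6 mol %), CuI (2 mol %), i-Pr2NH, 1,4-dioxane, rt to 40 °C
Reagents that add atoms: ethynyltrimethylsilane, C#C[Si](C)(C)C
Why: Sonogashira coupling of the remaining, unhindered aryl bromide; the bulky electron-rich phosphine lets an electron-rich bromide react near room temperature, and the silyl cap prevents double coupling.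

Step 11
Reactants: 17 tert-butyl{[(2R,3R)-8-methoxy-3-[3-methoxy-4-(methoxymethoxy)phenyl]-6-[(trimethylsilyl)ethynyl]-2,3-dihydro-1,4-benzodioxin-2-yl]methoxy}dimethylsilane
Product: 18 tert-butyl{[(2R,3R)-6-ethynyl-8-methoxy-3-[3-methoxy-4-(methoxymethoxy)phenyl]-2,3-dihydro-1,4-benzodioxin-2-yl]methoxy}dimethylsilane
Conditions: K2CO3 (0.2 equiv), MeOH–THF, rt
Reagents that add atoms: none
Why: Methanolysis of the alkynyl C–Si bond under catalytic carbonate; the primary tert-butyldimethylsilyl ether and the aryl acetal are stable to these conditions.

Step 12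
Reactants: 5 2-iodo-3,5-bis(methoxymethoxy)phenol; 19 carbon monoxide; 18 tert-butyl{[(2R,3R)-6-ethynyl-8-methoxy-3-[3-methoxy-4-(methoxymethoxy)phenyl]-2,3-dihydro-1,4-benzodioxin-2-yl]methoxy}dimethylsilane
Product: 22 2-[(2R,3R)-2-({[tert-butyl(dimethyl)silyl]oxy}methyl)-8-methoxy-3-[3-methoxy-4-(methoxymethoxy)phenyl]-2,3-dihydro-1,4-benzodioxin-6-yl]-5,7-bis(methoxymethoxy)-4H-chromen-4-one, via ynone 20 (not isolated), via enaminone 21 (not isolated)
Conditions: PdCl2(PPh3)2 (5 mol %), Et2NH (10 equiv), CO (5 bar), DMF, 60 °C
Reagents that add atoms: diethylamine, CCNCC (nitrogen and ethyl groups of intermediate 21 only)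
Why: PdCl2(PPh3)2 is reduced in the flask to zerovalent palladium, which inserts into the C–I bond of 5; CO (19) then inserts to give an aroyl complex of divalent palladium, the amine-deprotonated alkyne 18 is transferred to it, and reductive elimination releases ynone 20 (C4a–C4 and C4–C3 formed). Diethylamine adds to 20 in conjugate fashion to give enaminone 21, and the ortho phenol then attacks C2 and expels the amine, which forms O1–C2. The closest known reaction type is the palladium-catalysed carbonylative Sonogashira coupling–cyclisation of 2-iodophenols with terminal arylalkynes to flavones. Ring C closes in the 6-endo mode, as an addition–elimination at the trigonal C2 of 21. No stereocentre is formed; the two existing ones are remote from the reacting carbons and see only a weak amine base at moderate temperature. Three selectivities are needed: CO insertion before alkynyl transfer (otherwise a 2-arylbenzofuran results), capture of the aroylpalladium by the acetylide and not by the amine, and 6-endo instead of 5-exo closure (aurone). The first is secured by the electron-rich, doubly ortho-substituted aryl group, which migrates to CO quickly, together with CO pressure and the absence of a copper co-catalyst; the second by a moderate temperature and a full equivalent of alkyne; the third by the secondary amine, which turns the ynone into 21 so that C2 is the only electrophilic carbon the phenol can reach.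

Step 13
Reactants: 22 2-[(2R,3R)-2-({[tert-butyl(dimethyl)silyl]oxy}methyl)-8-methoxy-3-[3-methoxy-4-(methoxymethoxy)phenyl]-2,3-dihydro-1,4-benzodioxin-6-yl]-5,7-bis(methoxymethoxy)-4H-chromen-4-one
Product: 23 5'-methoxyhydnocarpin, 5,7-dihydroxy-2-[(2R,3R)-3-(4-hydroxy-3-methoxyphenyl)-2-(hydroxymethyl)-8-methoxy-2,3-dihydro-1,4-benzodioxin-6-yl]-4H-chromen-4-one
Conditions: HCl (2 M), MeOH–THF, 40 °C
Reagents that add atoms: none
Why: Acid-catalysed transacetalisation of the three aryl methoxymethyl ethers and solvolysis of the primary silyl ether in one operation; methyl ethers and the chromone are inert, and the temperature is kept low so that the benzylic Cα–O bond is not ionised.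

## Compound list

1 | resorcinol | Oc1cccc(O)c1 | starting material
2 | 1,3-bis(methoxymethoxy)benzene | COCOc1cccc(OCOC)c1 | intermediate
3 | 2-[3,5-bis(methoxymethoxy)phenyl]-4,4,5,5-tetramethyl-1,3,2-dioxaborolane | COCOc1cc(OCOC)cc(c1)B1OC(C)(C)C(C)(C)O1 | intermediate (not isolated)
4 | 3,5-bis(methoxymethoxy)phenol | COCOc1cc(O)cc(OCOC)c1 | intermediate
5 | 2-iodo-3,5-bis(methoxymethoxy)phenol | Oc1cc(OCOC)cc(OCOC)c1I | intermediate
6 | vanillin | COc1cc(C=O)ccc1O | starting material
7 | 3-methoxy-4-(methoxymethoxy)benzaldehyde | COCOc1ccc(C=O)cc1OC | intermediate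
8 | 2,4-dibromo-6-methoxyphenol | COc1cc(Br)cc(Br)c1O | starting material
9 | (S)-4-benzyl-3-(chloroacetyl)oxazolidin-2-one | ClCC(=O)N1[C@@H](Cc2ccccc2)COC1=O | starting material
10 | (S)-4-benzyl-3-[(2,4-dibromo-6-methoxyphenoxy)acetyl]oxazolidin-2-one | COc1cc(Br)cc(Br)c1OCC(=O)N1[C@@H](Cc2ccccc2)COC1=O | intermediate
11 | Z dibutylboron enolate of 10 | COc1cc(Br)cc(Br)c1O/C=C(\OB(CCCC)CCCC)N1[C@@H](Cc2ccccc2)COC1=O | intermediate (not isolated)
12 | dibutylboron aldolate of 13 | COCOc1ccc(cc1OC)[C@@H](OB(CCCC)CCCC)[C@H](Oc1c(Br)cc(Br)cc1OC)C(=O)N1[C@@H](Cc2ccccc2)COC1=O | intermediate (not isolated)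
13 | (S)-4-benzyl-3-[(2S,3R)-2-(2,4-dibromo-6-methoxyphenoxy)-3-hydroxy-3-[3-methoxy-4-(methoxymethoxy)phenyl]propanoyl]oxazolidin-2-one | COCOc1ccc(cc1OC)[C@@H](O)[C@H](Oc1c(Br)cc(Br)cc1OC)C(=O)N1[C@@H](Cc2ccccc2)COC1=O | intermediate
14 | (1R,2R)-2-(2,4-dibromo-6-methoxyphenoxy)-1-[3-methoxy-4-(methoxymethoxy)phenyl]propane-1,3-diol | COCOc1ccc(cc1OC)[C@@H](O)[C@H](Oc1c(Br)cc(Br)cc1OC)CO | intermediate
15 | (1R,2R)-3-[tert-butyl(dimethyl)silyl]oxy-2-(2,4-dibromo-6-methoxyphenoxy)-1-[3-methoxy-4-(methoxymethoxy)phenyl]propan-1-ol | COCOc1ccc(cc1OC)[C@@H](O)[C@H](Oc1c(Br)cc(Br)cc1OC)CO[Si](C)(C)C(C)(C)C | intermediate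
16 | tert-butyl{[(2R,3R)-6-bromo-8-methoxy-3-[3-methoxy-4-(methoxymethoxy)phenyl]-2,3-dihydro-1,4-benzodioxin-2-yl]methoxy}dimethylsilane (trans) | COc1cc([C@H]2Oc3cc(Br)cc(OC)c3O[C@@H]2CO[Si](C)(C)C(C)(C)C)ccc1OCOC | intermediate
17 | tert-butyl{[(2R,3R)-8-methoxy-3-[3-methoxy-4-(methoxymethoxy)phenyl]-6-[(trimethylsilyl)ethynyl]-2,3-dihydro-1,4-benzodioxin-2-yl]methoxy}dimethylsilane | COc1cc([C@H]2Oc3cc(C#C[Si](C)(C)C)cc(OC)c3O[C@@H]2CO[Si](C)(C)C(C)(C)C)ccc1OCOC | intermediate
18 | tert-butyl{[(2R,3R)-6-ethynyl-8-methoxy-3-[3-methoxy-4-(methoxymethoxy)phenyl]-2,3-dihydro-1,4-benzodioxin-2-yl]methoxy}dimethylsilane | COc1cc([C@H]2Oc3cc(C#C)cc(OC)c3O[C@@H]2CO[Si](C)(C)C(C)(C)C)ccc1OCOC | intermediate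
19 | carbon monoxide | [C-]#[O+] | starting material
20 | 1-[2-hydroxy-4,6-bis(methoxymethoxy)phenyl]-3-[(2R,3R)-2-({[tert-butyl(dimethyl)silyl]oxy}methyl)-8-methoxy-3-[3-methoxy-4-(methoxymethoxy)phenyl]-2,3-dihydro-1,4-benzodioxin-6-yl]prop-2-yn-1-one | COc1cc([C@H]2Oc3cc(C#CC(=O)c4c(O)cc(OCOC)cc4OCOC)cc(OC)c3O[C@@H]2CO[Si](C)(C)C(C)(C)C)ccc1OCOC | intermediate (not isolated)
21 | (E)-3-(diethylamino)-1-[2-hydroxy-4,6-bis(methoxymethoxy)phenyl]-3-[(2R,3R)-2-({[tert-butyl(dimethyl)silyl]oxy}methyl)-8-methoxy-3-[3-methoxy-4-(methoxymethoxy)phenyl]-2,3-dihydro-1,4-benzodioxin-6-yl]prop-2-en-1-one (alkene geometry not relevant to the outcome) | COc1cc([C@H]2Oc3cc(/C(N(CC)CC)=C\C(=O)c4c(O)cc(OCOC)cc4OCOC)cc(OC)c3O[C@@H]2CO[Si](C)(C)C(C)(C)C)ccc1OCOC | intermediate (not isolated)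
22 | 2-[(2R,3R)-2-({[tert-butyl(dimethyl)silyl]oxy}methyl)-8-methoxy-3-[3-methoxy-4-(methoxymethoxy)phenyl]-2,3-dihydro-1,4-benzodioxin-6-yl]-5,7-bis(methoxymethoxy)-4H-chromen-4-one | COc1cc([C@H]2Oc3cc(-c4cc(=O)c5c(OCOC)cc(OCOC)cc5o4)cc(OC)c3O[C@@H]2CO[Si](C)(C)C(C)(C)C)ccc1OCOC | intermediate
23 | 5'-methoxyhydnocarpin, 5,7-dihydroxy-2-[(2R,3R)-3-(4-hydroxy-3-methoxyphenyl)-2-(hydroxymethyl)-8-methoxy-2,3-dihydro-1,4-benzodioxin-6-yl]-4H-chromen-4-one | COc1cc([C@H]2Oc3cc(-c4cc(=O)c5c(O)cc(O)cc5o4)cc(OC)c3O[C@@H]2CO)ccc1O | target

## Step count and least certain steps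

Total: 13 steps. Longest linear sequence: 9 steps (steps 5 to 13, from 8 and 9).

Step 12 (key step).
- What may go wrong: the aroylpalladium intermediate may be captured by diethylamine, giving an amide instead of the ynone, because the amine is in large excess and the aryl group is hindered. The alkyne may also be transferred before CO insertion, followed by cyclisation to a benzofuran. Oxidative addition to the electron-rich, doubly ortho-substituted C–I bond may be slow.
- Fallback (sets out from 4 and 18, returns at 23), without palladium or CO: phenol 4 is protected (MOMCl, i-Pr2NEt) to 1,3,5-tris(methoxymethoxy)benzene F1. F1 is lithiated between two acetal oxygens (n-BuLi, THF, 0 °C; all three ring positions are equivalent) and formylated with DMF to 2,4,6-tris(methoxymethoxy)benzaldehyde F2. The lithium acetylide of 18 (n-BuLi, THF, −78 °C) adds to F2 to give propargylic alcohol F3 (both carbinol epimers). MnO2 oxidises F3 to ynone F4, and diethylamine adds to give enaminone F5. HCl in methanol then removes the four acetals and the silyl ether, and a freed ortho phenol displaces the amine at C2, which closes ring C and gives 23 directly.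

Step 9 (copper ring closure).
- What may go wrong: the benzylic alkoxide is hindered and the closure may be slow. Under the carbonate base the silyl group can migrate from the primary to the benzylic oxygen, which blocks the reacting oxygen, and prolonged heating allows reductive loss of bromine.
- Fallback (sets out from 14, returns at 16): the etherification is run on diol 14 with the same CuI–phenanthroline–Cs2CO3 system. No silyl group can migrate, the alcohol is less encumbered, and six-membered closure through the benzylic oxygen is expected to outrun seven-membered closure through the primary one. This gives [(2R,3R)-6-bromo-8-methoxy-3-[3-methoxy-4-(methoxymethoxy)phenyl]-2,3-dihydro-1,4-benzodioxin-2-yl]methanol F6, which is silylated (TBSCl, imidazole) to 16.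

Step 3 (iodination).
- What may go wrong: poor regioselectivity. Attack at the position between the two acetals gives an iodide that cannot close ring C, and the very electron-rich ring may take up a second iodine.
- Fallback (sets out from 4, returns at 5), by directed metalation instead of electrophilic substitution: 4 is acylated with diethylcarbamoyl chloride (NaH, THF) to 3,5-bis(methoxymethoxy)phenyl diethylcarbamate F7. s-BuLi–TMEDA (THF, −78 °C) removes the proton between the carbamate and one acetal, where the strongest directing group and a second one cooperate. Iodine then gives 2-iodo-3,5-bis(methoxymethoxy)phenyl diethylcarbamate F8. Hydrolysis of the carbamate (NaOH, EtOH–H2O, reflux) gives 5.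

Step 13 (global deprotection).
- What may go wrong: ionisation of the benzylic Cα–O bond in acidic methanol, with epimerisation at Cα or opening of the dioxane by the solvent, before the last acetal has gone.
- Fallback (sets out from 22, returns at 23), in two stages without a protic acid: Bu4NF (THF, 0 °C) removes the silyl ether to give 2-[(2R,3R)-2-(hydroxymethyl)-8-methoxy-3-[3-methoxy-4-(methoxymethoxy)phenyl]-2,3-dihydro-1,4-benzodioxin-6-yl]-5,7-bis(methoxymethoxy)-4H-chromen-4-one F9. ZnBr2 with propane-1-thiol (CH2Cl2, 0 °C, short contact) then cleaves the three acetals by thiol capture of the methoxymethyl group and gives 23.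

## Further compounds

F1 | step 12 | 1,3,5-tris(methoxymethoxy)benzene | COCOc1cc(OCOC)cc(OCOC)c1
F2 | step 12 | 2,4,6-tris(methoxymethoxy)benzaldehyde | COCOc1cc(OCOC)c(C=O)c(OCOC)c1
F3 | step 12 | 3-[(2R,3R)-2-({[tert-butyl(dimethyl)silyl]oxy}methyl)-8-methoxy-3-[3-methoxy-4-(methoxymethoxy)phenyl]-2,3-dihydro-1,4-benzodioxin-6-yl]-1-[2,4,6-tris(methoxymethoxy)phenyl]prop-2-yn-1-ol (both carbinol epimers) | COc1cc([C@H]2Oc3cc(C#CC(O)c4c(OCOC)cc(OCOC)cc4OCOC)cc(OC)c3O[C@@H]2CO[Si](C)(C)C(C)(C)C)ccc1OCOC
F4 | step 12 | 3-[(2R,3R)-2-({[tert-butyl(dimethyl)silyl]oxy}methyl)-8-methoxy-3-[3-methoxy-4-(methoxymethoxy)phenyl]-2,3-dihydro-1,4-benzodioxin-6-yl]-1-[2,4,6-tris(methoxymethoxy)phenyl]prop-2-yn-1-one | COc1cc([C@H]2Oc3cc(C#CC(=O)c4c(OCOC)cc(OCOC)cc4OCOC)cc(OC)c3O[C@@H]2CO[Si](C)(C)C(C)(C)C)ccc1OCOC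
F5 | step 12 | (E)-3-(diethylamino)-3-[(2R,3R)-2-({[tert-butyl(dimethyl)silyl]oxy}methyl)-8-methoxy-3-[3-methoxy-4-(methoxymethoxy)phenyl]-2,3-dihydro-1,4-benzodioxin-6-yl]-1-[2,4,6-tris(methoxymethoxy)phenyl]prop-2-en-1-one | COc1cc([C@H]2Oc3cc(/C(N(CC)CC)=C\C(=O)c4c(OCOC)cc(OCOC)cc4OCOC)cc(OC)c3O[C@@H]2CO[Si](C)(C)C(C)(C)C)ccc1OCOC
F6 | step 9 | [(2R,3R)-6-bromo-8-methoxy-3-[3-methoxy-4-(methoxymethoxy)phenyl]-2,3-dihydro-1,4-benzodioxin-2-yl]methanol | COc1cc([C@H]2Oc3cc(Br)cc(OC)c3O[C@@H]2CO)ccc1OCOC
F7 | step 3 | 3,5-bis(methoxymethoxy)phenyl diethylcarbamate | CCN(CC)C(=O)Oc1cc(OCOC)cc(OCOC)c1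
F8 | step 3 | 2-iodo-3,5-bis(methoxymethoxy)phenyl diethylcarbamate | CCN(CC)C(=O)Oc1cc(OCOC)cc(OCOC)c1I
F9 | step 13 | 2-[(2R,3R)-2-(hydroxymethyl)-8-methoxy-3-[3-methoxy-4-(methoxymethoxy)phenyl]-2,3-dihydro-1,4-benzodioxin-6-yl]-5,7-bis(methoxymethoxy)-4H-chromen-4-one | COc1cc([C@H]2Oc3cc(-c4cc(=O)c5c(OCOC)cc(OCOC)cc5o4)cc(OC)c3O[C@@H]2CO)ccc1OCOC
A1 | alternative 1 | (2R,3R)-3-(4-hydroxy-3-methoxyphenyl)-2-(hydroxymethyl)-8-methoxy-2,3-dihydro-1,4-benzodioxine-6-carbaldehyde | COc1cc([C@H]2Oc3cc(C=O)cc(OC)c3O[C@@H]2CO)ccc1O
A2 | alternative 1 | 4-{[(2R)-1-hydroxy-3-(methoxymethoxy)-1-[3-methoxy-4-(methoxymethoxy)phenyl]propan-2-yl]oxy}-3-methoxy-5-(methoxymethoxy)benzaldehyde (either carbinol epimer) | COCOc1cc(C=O)cc(OC)c1O[C@H](COCOC)C(O)c1ccc(OCOC)c(OC)c1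
A3 | alternative 2 | 2-ethyl 6-methyl (2S,3R)-8-methoxy-3-[3-methoxy-4-(methoxymethoxy)phenyl]-2,3-dihydro-1,4-benzodioxine-2,6-dicarboxylate (trans) | COc1cc([C@H]2Oc3cc(C(=O)OC)cc(OC)c3O[C@@H]2C(=O)OCC)ccc1OCOC
A4 | alternative 2 | methyl 4-bromo-3-hydroxy-5-methoxybenzoate | COC(=O)c1cc(O)c(Br)c(OC)c1
A5 | alternative 2 | ethyl (2S,3S)-3-[3-methoxy-4-(methoxymethoxy)phenyl]oxirane-2-carboxylate (cis) | CCOC(=O)[C@H]1O[C@H]1c1ccc(OCOC)c(OC)c1
A6 | alternative 3 | 2-[(2R,3R)-2-({[tert-butyl(dimethyl)silyl]oxy}methyl)-8-methoxy-3-[3-methoxy-4-(methoxymethoxy)phenyl]-2,3-dihydro-1,4-benzodioxin-6-yl]-5,7-dihydroxy-4H-chromen-4-one | COc1cc([C@H]2Oc3cc(-c4cc(=O)c5c(O)cc(O)cc5o4)cc(OC)c3O[C@@H]2CO[Si](C)(C)C(C)(C)C)ccc1OCOC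
A7 | alternative 3 | methyl 4-{6-[(2R,3R)-2-({[tert-butyl(dimethyl)silyl]oxy}methyl)-8-methoxy-3-[3-methoxy-4-(methoxymethoxy)phenyl]-2,3-dihydro-1,4-benzodioxin-6-yl]-4-oxo-4H-pyran-2-yl}-3-oxobutanoate | COc1cc([C@H]2Oc3cc(-c4cc(=O)cc(CC(=O)CC(=O)OC)o4)cc(OC)c3O[C@@H]2CO[Si](C)(C)C(C)(C)C)ccc1OCOC
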